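The α-methylene-γ-butyrolactone (O–C6–C7–C11(=C13H2)–C12=O, germacranolide numbering) shares its C6–C7 bond with the ten-membered carbocycle. The route therefore culminates in a carbonylative [2+2+1] union (hetero-Pauson–Khand type) of an aldehyde (C6=O), the internal C7=C11 π-bond of a terminal allene and CO (C12): one operation forms C6–C7 and C11–C12, closes both rings and sets C6 and C7 under control of C8. Its precursor is an acyclic enal–allene that already carries the C8 methacrylate, the 1,10-epoxide with the C14 acetate and a PMB-protected C15 alcohol; it is built from two small alkynes, oxirane and an allenylstannane.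

Key step: step 17

Numbering: germacranolide numbering of the target is used for all intermediates (ring C1–C10; C11, C12, C13 = lactone α-carbon, carbonyl, methylene; C14 on C10; C15 on C4).
Assumption: the R,R form of the diazaborolidine controller in step 10 is taken to give the 8S carbinol (closed chair model of this reagent class); if the sense is opposite, its S,S enantiomer is used with no other change.

Step 1
Reactants: 1 but-2-yne-1,4-diol
Product: 2 4-[(4-methoxybenzyl)oxy]but-2-yn-1-ol
Conditions: NaH (1 equiv), 4-methoxybenzyl chloride, Bu4NI (cat.), THF/DMF, 0 °C to rt, excess of 1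
Reagents that add atoms: 4-methoxybenzyl chloride, COc1ccc(CCl)cc1
Why: Williamson etherification, in which an excess of the symmetric diol should hold the reaction at the mono-ether.

Step 2
Reactants: 2 4-[(4-methoxybenzyl)oxy]but-2-yn-1-ol
Product: 3 (Z)-3-iodo-4-[(4-methoxybenzyl)oxy]but-2-en-1-ol
Conditions: Red-Al [NaAlH2(OCH2CH2OMe)2], THF, 0 °C; then I2, THF, −78 °C
Reagents that add atoms: iodine, II
Why: Hydroxyl-directed trans-hydroalumination places aluminium on the distal alkyne carbon (C4) in a five-membered alkoxyalanate, and iodinolysis with retention should give the iodide cis to the CH2OH group, which fixes the later C4=C5 geometry.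

Step 3
Reactants: 3 (Z)-3-iodo-4-[(4-methoxybenzyl)oxy]but-2-en-1-ol
Product: 4 (Z)-tert-butyl({3-iodo-4-[(4-methoxybenzyl)oxy]but-2-en-1-yl}oxy)diphenylsilane
Conditions: TBDPSCl, imidazole, CH2Cl2, 0 °C to rt
Reagents that add atoms: tert-butyl(chloro)diphenylsilane, CC(C)(C)[Si](Cl)(c1ccccc1)c1ccccc1
Why: Standard silylation of the primary allylic alcohol (C6–OH), giving a group that outlasts the later TBS removal.

Step 4
Reactants: 5 tert-butyldimethyl(prop-2-yn-1-yloxy)silane; 6 oxirane
Product: 7 5-[(tert-butyldimethylsilyl)oxy]pent-3-yn-1-ol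
Conditions: n-BuLi, THF, −78 °C; then BF3·OEt2, 6, −78 °C
Reagents that add atoms: none
Why: BF3-promoted SN2 opening of an epoxide by a lithium acetylide, a reliable route to homopropargylic alcohols.

Step 5
Reactants: 7 5-[(tert-butyldimethylsilyl)oxy]pent-3-yn-1-ol
Product: 8 tert-butyl[(5-iodopent-2-yn-1-yl)oxy]dimethylsilane
Conditions: I2, PPh3, imidazole, CH2Cl2, 0 °C
Reagents that add atoms: iodine, II
Why: Appel-type iodination of a primary alcohol, to which the silyl ether and the alkyne are inert.

Step 6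
Reactants: 8 tert-butyl[(5-iodopent-2-yn-1-yl)oxy]dimethylsilane; 4 (Z)-tert-butyl({3-iodo-4-[(4-methoxybenzyl)oxy]but-2-en-1-yl}oxy)diphenylsilane
Product: 10 enyne TBSO–C14H2–C10≡C1–C2H2–C3H2–C4(C15H2OPMB)=C5H–C6H2–OTBDPS (C3 cis to C6), via alkylzinc iodide 9 (not isolated)
Conditions: Zn dust, LiCl, THF, 40 °C; then 4, Pd(PPh3)4 (5 mol %), THF, rt to 50 °C
Reagents that add atoms: zinc, [Zn] (kept only in intermediate 9)
Why: Negishi sp3–sp2 coupling, in which oxidative addition and reductive elimination proceed with retention at the alkenyl carbon, so that C3 takes the place of iodine cis to C6.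

Step 7
Reactants: 10 enyne TBSO–C14H2–C10≡C1–C2H2–C3H2–C4(C15H2OPMB)=C5H–C6H2–OTBDPS
Product: 11 alkenylstannane (Bu3Sn on C10 and H on C1; C14 cis to C2; tin trans to C2)
Conditions: Bu3SnH, PdCl2(PPh3)2 (2 mol %), THF, 0 °C
Reagents that add atoms: tributyltin hydride, CCCC[SnH](CCCC)CCCC
Why: Palladium-catalysed syn-hydrostannation, in which the propargylic oxygen should direct tin to the proximal carbon C10 and the syn addition places C14 cis to C2.

Step 8
Reactants: 11 alkenylstannane (Bu3Sn on C10); 6 oxirane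
Product: 13 homoallylic alcohol HO–C8H2–C9H2–C10(C14H2OTBS)=C1H– (C9 trans to C2), via alkenyllithium 12 (not isolated)
Conditions: n-BuLi, THF, −78 °C; then BF3·OEt2, 6, −78 °C
Reagents that add atoms: n-butyllithium, CCCC[Li] (lithium kept only in intermediate 12)
Why: Tin–lithium exchange with retention of the olefin geometry followed by BF3-promoted SN2 opening of oxirane, which attaches C9–C8 trans to C2 on the C1=C10 olefin.

Step 9
Reactants: 13 homoallylic alcohol (C8–OH)
Product: 14 β,γ-unsaturated aldehyde (C8 = CHO)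
Conditions: Dess–Martin periodinane, NaHCO3, CH2Cl2, 0 °C; used at once without chromatography
Reagents that add atoms: none
Why: Buffered Dess–Martin oxidation is neutral and fast, so the aldehyde should form without migration of the C1=C10 double bond into conjugation.

Step 10
Reactants: 14 β,γ-unsaturated aldehyde (C8 = CHO); 15 tributyl(propa-1,2-dien-1-yl)stannane
Product: 17 (8S)-allenyl carbinol C8H(OH)–C7H=C11=C13H2, via B-propargyl diazaborolidine 16 (not isolated)
Conditions: (4R,5R)-2-bromo-4,5-diphenyl-1,3-bis(4-tolylsulfonyl)-1,3,2-diazaborolidine, 15, CH2Cl2, 0 °C to rt; then 14, −78 °C; aqueous work-up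
Reagents that add atoms: (4R,5R)-2-bromo-4,5-diphenyl-1,3-bis(4-tolylsulfonyl)-1,3,2-diazaborolidine, BrB1N(S(=O)(=O)c2ccc(C)cc2)[C@H](c2ccccc2)[C@@H](c2ccccc2)N1S(=O)(=O)c1ccc(C)cc1 (boron and ligand kept only in intermediate 16)
Why: Tin-to-boron exchange (SE2') gives the chiral propargylborane, which adds to the aldehyde through a closed six-membered SE2' transition state to give the allenyl carbinol, the C2-symmetric bis-sulfonamide ligand differentiating the aldehyde faces and setting C8 as S.

Step 11
Reactants: 17 (8S)-allenyl carbinol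
Product: 18 (8S)-allenyl methacrylate
Conditions: methacrylic anhydride, Et3N, DMAP (cat.), CH2Cl2, 0 °C
Reagents that add atoms: methacrylic anhydride, CC(=C)C(=O)OC(=O)C(C)=C
Why: DMAP-catalysed acylation of the secondary alcohol, which leaves the C8 configuration untouched and blocks any later attack of the hydroxyl on the allene.

Step 12
Reactants: 18 (8S)-allenyl methacrylate
Product: 19 C14 allylic alcohol (TBS removed; TBDPS and PMB kept)
Conditions: camphorsulfonic acid (cat.), MeOH/CH2Cl2, 0 °C
Reagents that add atoms: none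
Why: Acid-catalysed methanolysis cleaves the primary TBS ether much faster than the TBDPS ether and leaves the PMB ether, the ester and the allene alone.

Step 13
Reactants: 19 C14 allylic alcohol
Product: 20 (8S,1R,10S)-epoxy alcohol (1,10-epoxide; C14–OH)
Conditions: Ti(OiPr)4 (20 mol %), L-(+)-diethyl tartrate (24 mol %), t-BuOOH, 4 Å MS, CH2Cl2, −20 °C
Reagents that add atoms: tert-butyl hydroperoxide, CC(C)(C)OO
Why: Sharpless asymmetric epoxidation, in which only the C1=C10 olefin carries a free allylic hydroxyl; L-(+)-tartrate delivers oxygen to the enantioface that gives 10S (the sense that gives 2S epoxides from simple 2-alken-1-ols), and the olefin geometry (C14 cis to C2) then makes C1 R.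

Step 14
Reactants: 20 (8S,1R,10S)-epoxy alcohol
Product: 21 (8S,1R,10S)-epoxy acetate (C14–OAc)
Conditions: Ac2O, pyridine, DMAP (cat.), CH2Cl2, 0 °C
Reagents that add atoms: acetic anhydride, CC(=O)OC(C)=O
Why: Mild acetylation of the primary epoxy alcohol, which does not touch the epoxide stereocenters.

Step 15
Reactants: 21 (8S,1R,10S)-epoxy acetate
Product: 22 C6 allylic alcohol (TBDPS removed)
Conditions: HF·pyridine, pyridine, THF, 0 °C to rt
Reagents that add atoms: none
Why: Buffered fluoride cleavage of the primary TBDPS ether, under which esters, the trisubstituted epoxide, the allene and the PMB ether should survive.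

Step 16
Reactants: 22 C6 allylic alcohol
Product: 23 (8S,1R,10S)-enal–allene (C6 = CHO, cis to C3)
Conditions: MnO2, CH2Cl2, rt
Reagents that add atoms: none
Why: Chemoselective oxidation of the only allylic alcohol under neutral conditions, which keeps the enal geometry.

Step 17
Reactants: 23 (8S,1R,10S)-enal–allene; 24 carbon monoxide
Product: 25 15-O-PMB ether of the target (6R,7R,8S,1R,10S)
Conditions: Ru3(CO)12 (10 mol %), CO (20 atm), 1,4-dioxane, 110 °C, slow addition of 23 to a final 2 mM
Reagents that add atoms: none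
Why: Proposed new method: a ruthenium carbonyl fragment binds the C6 aldehyde and the internal C7=C11 π-bond of the allene, oxidative cyclisation gives a 2-oxaruthenacyclopentane with an exocyclic C11=C13 methylene (C6–C7 formed), CO inserts into the Ru–C11 bond (C11–C12 formed) and C12–O reductive elimination releases the lactone and zerovalent ruthenium. The closest known reaction type is the Ru3(CO)12-catalysed cyclocarbonylation (hetero-Pauson–Khand reaction) of allenyl aldehydes with short tethers, which gives bicyclic α-methylene-γ-butyrolactones fused to five- or six-membered carbocycles; closing a ten-membered ring in this way has no precedent. The carbocycle closes in a 10-exo-trig mode at the allene terminus C7, and the lactone is assembled by the [2+2+1] union of C6=O, C7=C11 and CO around the shared C6–C7 bond. C6 and C7 are set together in the oxidative cyclisation, trans to each other because C5 and C8 take pseudo-equatorial positions on the metallacycle, and their absolute sense follows from C8: with the C8–H bond eclipsing the allene, C6 reaches C7 from the face of the tether carbon C9, anti to the C8–O bond. The step needs the proximal and not the terminal π-bond of the allene, and ring closure instead of oligomerisation; the first rests on the preference of this catalyst for the internal π-bond and on the C8 ester carbonyl next to it, the second on the cis enal and the trans epoxide, which pre-bend the eight-carbon tether, and on slow addition at high dilution.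

Step 18
Reactants: 25 15-O-PMB ether of the target
Product: 26 target CNP0306006.2
Conditions: DDQ, CH2Cl2/pH 7 phosphate buffer, 0 °C
Reagents that add atoms: none
Why: Oxidative PMB cleavage by hydride abstraction at the electron-rich benzylic position, under neutral conditions that leave the epoxide, both esters and the α-methylene lactone untouched.

Compound list
1 | but-2-yne-1,4-diol | OCC#CCO | starting material
2 | 4-[(4-methoxybenzyl)oxy]but-2-yn-1-ol | OCC#CCOCc1ccc(OC)cc1 | intermediate
3 | (Z)-3-iodo-4-[(4-methoxybenzyl)oxy]but-2-en-1-ol | OC/C=C(\I)COCc1ccc(OC)cc1 | intermediate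
4 | (Z)-tert-butyl({3-iodo-4-[(4-methoxybenzyl)oxy]but-2-en-1-yl}oxy)diphenylsilane | CC(C)(C)[Si](c1ccccc1)(c1ccccc1)OC/C=C(\I)COCc1ccc(OC)cc1 | intermediate
5 | tert-butyldimethyl(prop-2-yn-1-yloxy)silane | C#CCO[Si](C)(C)C(C)(C)C | starting material
6 | oxirane | C1CO1 | starting material
7 | 5-[(tert-butyldimethylsilyl)oxy]pent-3-yn-1-ol | OCCC#CCO[Si](C)(C)C(C)(C)C | intermediate
8 | tert-butyl[(5-iodopent-2-yn-1-yl)oxy]dimethylsilane | ICCC#CCO[Si](C)(C)C(C)(C)C | intermediate
9 | {5-[(tert-butyldimethylsilyl)oxy]pent-3-yn-1-yl}zinc iodide (not isolated) | I[Zn]CCC#CCO[Si](C)(C)C(C)(C)C | intermediate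
10 | enyne: C14 OTBS, C1≡C10 alkyne, C4=C5 olefin with C3 cis to C6, C15 OPMB, C6 OTBDPS | CC(C)(C)[Si](C)(C)OCC#CCC/C(COCc1ccc(OC)cc1)=C\CO[Si](c1ccccc1)(c1ccccc1)C(C)(C)C | intermediate
11 | alkenylstannane: as 10 with Bu3Sn on C10 and H on C1, C14 cis to C2 | CC(C)(C)[Si](C)(C)OC/C([Sn](CCCC)(CCCC)CCCC)=C\CC/C(COCc1ccc(OC)cc1)=C\CO[Si](c1ccccc1)(c1ccccc1)C(C)(C)C | intermediate
12 | alkenyllithium: as 11 with Li in place of Bu3Sn (not isolated) | [Li]/C(CO[Si](C)(C)C(C)(C)C)=C/CC/C(COCc1ccc(OC)cc1)=C\CO[Si](c1ccccc1)(c1ccccc1)C(C)(C)C | intermediate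
13 | homoallylic alcohol: C8 CH2OH, C1=C10 olefin with C9 trans to C2 and C14 OTBS | OCC/C(CO[Si](C)(C)C(C)(C)C)=C/CC/C(COCc1ccc(OC)cc1)=C\CO[Si](c1ccccc1)(c1ccccc1)C(C)(C)C | intermediate
14 | β,γ-unsaturated aldehyde: as 13 with C8 as CHO | O=CC/C(CO[Si](C)(C)C(C)(C)C)=C/CC/C(COCc1ccc(OC)cc1)=C\CO[Si](c1ccccc1)(c1ccccc1)C(C)(C)C | intermediate
15 | tributyl(propa-1,2-dien-1-yl)stannane | C=C=C[Sn](CCCC)(CCCC)CCCC | starting material
16 | (4R,5R)-4,5-diphenyl-2-(prop-2-yn-1-yl)-1,3-bis(4-tolylsulfonyl)-1,3,2-diazaborolidine (not isolated) | C#CCB1N(S(=O)(=O)c2ccc(C)cc2)[C@H](c2ccccc2)[C@@H](c2ccccc2)N1S(=O)(=O)c1ccc(C)cc1 | intermediate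
17 | (8S)-allenyl carbinol: C8H(OH)–C7H=C11=C13H2 | C=C=C[C@@H](O)C/C(CO[Si](C)(C)C(C)(C)C)=C/CC/C(COCc1ccc(OC)cc1)=C\CO[Si](c1ccccc1)(c1ccccc1)C(C)(C)C | intermediate
18 | (8S)-allenyl methacrylate | C=C=C[C@@H](OC(=O)C(C)=C)C/C(CO[Si](C)(C)C(C)(C)C)=C/CC/C(COCc1ccc(OC)cc1)=C\CO[Si](c1ccccc1)(c1ccccc1)C(C)(C)C | intermediate
19 | (8S)-C14 allylic alcohol | C=C=C[C@@H](OC(=O)C(C)=C)C/C(CO)=C/CC/C(COCc1ccc(OC)cc1)=C\CO[Si](c1ccccc1)(c1ccccc1)C(C)(C)C | intermediate
20 | (8S,1R,10S)-epoxy alcohol | C=C=C[C@@H](OC(=O)C(C)=C)C[C@@]1(CO)O[C@@H]1CC/C(COCc1ccc(OC)cc1)=C\CO[Si](c1ccccc1)(c1ccccc1)C(C)(C)C | intermediate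
21 | (8S,1R,10S)-epoxy acetate | C=C=C[C@@H](OC(=O)C(C)=C)C[C@@]1(COC(C)=O)O[C@@H]1CC/C(COCc1ccc(OC)cc1)=C\CO[Si](c1ccccc1)(c1ccccc1)C(C)(C)C | intermediate
22 | (8S,1R,10S)-C6 allylic alcohol | C=C=C[C@@H](OC(=O)C(C)=C)C[C@@]1(COC(C)=O)O[C@@H]1CC/C(COCc1ccc(OC)cc1)=C\CO | intermediate
23 | (8S,1R,10S)-enal–allene, CHO cis to C3 | C=C=C[C@@H](OC(=O)C(C)=C)C[C@@]1(COC(C)=O)O[C@@H]1CC/C(COCc1ccc(OC)cc1)=C\C=O | intermediate
24 | carbon monoxide | [C-]#[O+] | starting material
25 | 15-O-(4-methoxybenzyl) ether of the target (6R,7R,8S,1R,10S) | C=C(C)C(=O)O[C@H]1C[C@@]2(COC(C)=O)O[C@@H]2CC/C(COCc3ccc(OC)cc3)=C\[C@H]2OC(=O)C(=C)[C@H]12 | intermediate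
26 | CNP0306006.2 | C=C(C)C(=O)O[C@H]1C[C@@]2(COC(C)=O)O[C@@H]2CC/C(CO)=C\[C@H]2OC(=O)C(=C)[C@H]12 | target

Total step count: 18. Longest linear sequence: 16 steps (steps 1–3 and 6–18, from 1).

Steps most likely to fail

1. Step 17 (proposed new method). What may go wrong: oligomerisation in place of ten-membered ring closure, engagement of the terminal allene π-bond leading to a twelve-membered isomer, or poor facial control at C6 and C7. The fallback uses known chemistry, the CrCl2-mediated Nozaki–Hiyama–Kishi-type allylation that is established for closing germacranolide rings at C6–C7; it sets out from 11 and returns to the route at 25. The alkenyllithium from 11 opens (S)-triethyl(oxiran-2-ylmethoxy)silane (BF3·OEt2) to the secondary alcohol F1, which is acylated with methacrylic anhydride to the methacrylate F2. PPTS in MeOH removes the triethylsilyl group to give the primary alcohol F3, and Dess–Martin oxidation gives the α-acyloxy aldehyde F4. A Morita–Baylis–Hillman reaction with methyl acrylate (DABCO) gives the hydroxy acrylate F5. As in steps 12 to 16, TBS removal gives the diol F6, Sharpless epoxidation gives the epoxy diol F7, selective acetylation of the primary hydroxyl gives the acetate F8, TBDPS removal gives the allylic alcohol F9 and MnO2 gives the enal F10. NBS/Me2S converts the Baylis–Hillman alcohol with allylic transposition into the (Z)-2-(bromomethyl)enoate F11. CrCl2 in THF at high dilution then adds the allylchromium to the aldehyde through a chair transition state, and the alkoxide lactonises onto the methyl ester to give 25.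

2. Step 10. What may go wrong: isomerisation of the β,γ-unsaturated aldehyde into conjugation before the C–C bond forms, or weak facial control by the boron reagent. The fallback takes C8 from the chiral pool and avoids aldehyde 14; it sets out from 11 and returns at 18. 11 is converted as described above into alcohol F1, methacrylate F2, primary alcohol F3 and aldehyde F4. HC≡CMgBr in THF at −78 °C adds to F4 to give the propargylic alcohol F12 (both C7 epimers serve). A Mitsunobu reaction with 2-nitrobenzenesulfonylhydrazide (PPh3, DEAD), followed by loss of sulfinic acid and N2 from the propargylic diazene, delivers the terminal allene 18.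

3. Step 7. What may go wrong: delivery of tin to the distal alkyne carbon C1, or a mixture of regioisomers that cannot be separated. The fallback uses a free hydroxyl as the directing group; it sets out from 10 and returns at 11. Acid-catalysed methanolysis (camphorsulfonic acid, MeOH) removes the TBS group to give the propargylic alcohol F13. Palladium-catalysed hydrostannation of this free 2-alkyn-1-ol, for which proximal delivery is best precedented, gives the hydroxy stannane F14. TBSCl and imidazole return 11.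

Further compounds
F1 | step 17 | (8S)-secondary alcohol with C7H2–OSiEt3 (epoxide-opening product) | CC[Si](CC)(CC)OC[C@@H](O)C/C(CO[Si](C)(C)C(C)(C)C)=C/CC/C(COCc1ccc(OC)cc1)=C\CO[Si](c1ccccc1)(c1ccccc1)C(C)(C)C
F2 | step 17 | C8 methacrylate of F1 | CC[Si](CC)(CC)OC[C@@H](OC(=O)C(C)=C)C/C(CO[Si](C)(C)C(C)(C)C)=C/CC/C(COCc1ccc(OC)cc1)=C\CO[Si](c1ccccc1)(c1ccccc1)C(C)(C)C
F3 | step 17 | C7 primary alcohol | OC[C@@H](OC(=O)C(C)=C)C/C(CO[Si](C)(C)C(C)(C)C)=C/CC/C(COCc1ccc(OC)cc1)=C\CO[Si](c1ccccc1)(c1ccccc1)C(C)(C)C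
F4 | step 17 | C7 aldehyde (α-methacryloyloxy aldehyde) | O=C[C@@H](OC(=O)C(C)=C)C/C(CO[Si](C)(C)C(C)(C)C)=C/CC/C(COCc1ccc(OC)cc1)=C\CO[Si](c1ccccc1)(c1ccccc1)C(C)(C)C
F5 | step 17 | Baylis–Hillman adduct (methyl 2-methylene-3-hydroxy ester at C7, both C7 epimers) | COC(=O)C(=C)C(O)[C@@H](OC(=O)C(C)=C)C/C(CO[Si](C)(C)C(C)(C)C)=C/CC/C(COCc1ccc(OC)cc1)=C\CO[Si](c1ccccc1)(c1ccccc1)C(C)(C)C
F6 | step 17 | diol after TBS removal (C14–OH) | COC(=O)C(=C)C(O)[C@@H](OC(=O)C(C)=C)C/C(CO)=C/CC/C(COCc1ccc(OC)cc1)=C\CO[Si](c1ccccc1)(c1ccccc1)C(C)(C)C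
F7 | step 17 | (1R,10S)-epoxy diol | COC(=O)C(=C)C(O)[C@@H](OC(=O)C(C)=C)C[C@@]1(CO)O[C@@H]1CC/C(COCc1ccc(OC)cc1)=C\CO[Si](c1ccccc1)(c1ccccc1)C(C)(C)C
F8 | step 17 | C14 acetate of F7 | COC(=O)C(=C)C(O)[C@@H](OC(=O)C(C)=C)C[C@@]1(COC(C)=O)O[C@@H]1CC/C(COCc1ccc(OC)cc1)=C\CO[Si](c1ccccc1)(c1ccccc1)C(C)(C)C
F9 | step 17 | C6 allylic alcohol after TBDPS removal | COC(=O)C(=C)C(O)[C@@H](OC(=O)C(C)=C)C[C@@]1(COC(C)=O)O[C@@H]1CC/C(COCc1ccc(OC)cc1)=C\CO
F10 | step 17 | enal with Baylis–Hillman alcohol | COC(=O)C(=C)C(O)[C@@H](OC(=O)C(C)=C)C[C@@]1(COC(C)=O)O[C@@H]1CC/C(COCc1ccc(OC)cc1)=C\C=O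
F11 | step 17 | (Z)-2-(bromomethyl)enoate–enal (cyclisation precursor) | COC(=O)/C(CBr)=C/[C@@H](OC(=O)C(C)=C)C[C@@]1(COC(C)=O)O[C@@H]1CC/C(COCc1ccc(OC)cc1)=C\C=O
F12 | step 10 | propargylic alcohol at C7 (both epimers) | C#CC(O)[C@@H](OC(=O)C(C)=C)C/C(CO[Si](C)(C)C(C)(C)C)=C/CC/C(COCc1ccc(OC)cc1)=C\CO[Si](c1ccccc1)(c1ccccc1)C(C)(C)C
F13 | step 7 | propargylic alcohol (10 without TBS) | OCC#CCC/C(COCc1ccc(OC)cc1)=C\CO[Si](c1ccccc1)(c1ccccc1)C(C)(C)C
F14 | step 7 | (E)-2-(tributylstannyl) allylic alcohol (11 without TBS) | OC/C([Sn](CCCC)(CCCC)CCCC)=C\CC/C(COCc1ccc(OC)cc1)=C\CO[Si](c1ccccc1)(c1ccccc1)C(C)(C)C
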